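The route rests on disconnecting the C4–C5 bond of ring A. C5 is a methine wedged between two quaternary carbons (C4, carrying the gem-dimethyl group next to the C3 carbinol, and C10), so it is made by radical conjugate addition: a C3–C4 epoxide is opened by trivalent titanium to the C4 tertiary radical, which adds to C5 of a ring B enone (C5=C6–C7=O). One operation closes ring A, sets the cis A/B junction and unveils the 3β-hydroxyl. The precursor is a 4,4,5,6-substituted cyclohex-2-enone that already carries the C9 vinyl group, both ring B methyls, the C8 tertiary hydroxyl and the (S)-epoxide.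

Key step: step 7

Remark (assumptions): target numbering is used for all ring compounds (ring A = C1–C5 and C10, ring B = C5–C10; β = face of the C10 methyl); melonal is used as the racemate because its stereocentre is erased in step 2; the C8 hydroxyl is installed before ring closure because C8 is then the only enolisable carbon, and methylation is a separate enolate step because the rhodium enolate is protonated in the aqueous medium.

Step 1
Reactants: 1 melonal (racemic 2,6-dimethylhept-5-enal); 2 methyl vinyl ketone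
Product: 5 (±)-4-methyl-4-(4-methylpent-3-en-1-yl)cyclohex-2-en-1-one, via pyrrolidine enamine 3 (not isolated), via keto aldehyde 4 (not isolated)
Conditions: pyrrolidine, K2CO3, toluene, 25 °C; then 2, 0 → 25 °C; then AcOH/NaOAc/H2O, 90 °C
Reagents that add atoms: none
Why: Stork enamine Michael addition of the α-branched aldehyde to the enone followed by intramolecular aldol condensation (Robinson annulation) is the standard entry to 4,4-dialkylcyclohex-2-enones, and no stereocontrol is needed because C10 becomes non-stereogenic in step 2.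

Step 2
Reactants: 5 (±)-4-methyl-4-(4-methylpent-3-en-1-yl)cyclohex-2-en-1-one
Product: 7 4-methyl-4-(4-methylpent-3-en-1-yl)cyclohexa-2,5-dien-1-one, via trimethylsilyl dienol ether 6 (not isolated)
Conditions: LiN(iPr)2, Me3SiCl, THF, −78 °C; then Pd(OAc)2 (10 mol %), O2 (1 atm), DMSO, 40 °C
Reagents that add atoms: none
Why: Saegusa–Ito oxidation: kinetic deprotonation can only occur at C8 (C10 is quaternary), and divalent palladium dehydrosilylates the silyl dienol ether to the achiral cross-conjugated dienone without touching the isolated trisubstituted alkene.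

Step 3
Reactants: 7 4-methyl-4-(4-methylpent-3-en-1-yl)cyclohexa-2,5-dien-1-one; 8 potassium vinyltrifluoroborate
Product: 9 (4S,5R)-4-methyl-4-(4-methylpent-3-en-1-yl)-5-vinylcyclohex-2-en-1-one (vinyl cis to the C10 methyl)
Conditions: [Rh(cod)2]BF4 (3 mol %), (R)-BINAP (3.3 mol %), Et3N, toluene/H2O, 90 °C
Reagents that add atoms: none
Why: Desymmetrising rhodium-catalysed asymmetric conjugate addition (Hayashi–Miyaura reaction) of an alkenyltrifluoroborate to a cyclohexadienone: (R)-BINAP, by analogy with its known sense of induction on cyclohexenone, fixes C9, and the enone arm on which vinyl enters anti to the longer C10 substituent should react preferentially, so that C10 becomes stereogenic with vinyl cis to methyl (the C10 epimer is a diastereomer, removed by chromatography).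

Step 4
Reactants: 9 (4S,5R)-4-methyl-4-(4-methylpent-3-en-1-yl)-5-vinylcyclohex-2-en-1-one
Product: 11 (4S,5S,6S)-4,6-dimethyl-4-(4-methylpent-3-en-1-yl)-5-vinylcyclohex-2-en-1-one (C8 methyl trans to vinyl), via lithium dienolate 10 (not isolated)
Conditions: LiN(iPr)2, THF, −78 °C; then MeI, −78 → −40 °C
Reagents that add atoms: iodomethane, CI
Why: Kinetic enolate alkylation at C8, the only enolisable position (C6 is vinylic, C10 quaternary), with methyl iodide expected to enter trans to the neighbouring vinyl group; the C8 configuration is not critical because the centre is re-enolised in step 5.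

Step 5
Reactants: 11 (4S,5S,6S)-4,6-dimethyl-4-(4-methylpent-3-en-1-yl)-5-vinylcyclohex-2-en-1-one
Product: 13 (4S,5R,6S)-6-hydroxy-4,6-dimethyl-4-(4-methylpent-3-en-1-yl)-5-vinylcyclohex-2-en-1-one (8α-OH and 8β-CH3), via potassium dienolate 12 (not isolated)
Conditions: KN(SiMe3)2, THF, −78 °C; then 2-(phenylsulfonyl)-3-phenyloxaziridine, −78 °C; then AcOH
Reagents that add atoms: 2-(phenylsulfonyl)-3-phenyloxaziridine, O=S(=O)(c1ccccc1)N1OC1c1ccccc1
Why: Davis oxidation of the tetrasubstituted enolate: A(1,2) strain between the C8 methyl and the C9 vinyl group places vinyl pseudo-axial on the β face, so oxygen should be delivered to the α face, trans to vinyl.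

Step 6
Reactants: 13 (4S,5R,6S)-6-hydroxy-4,6-dimethyl-4-(4-methylpent-3-en-1-yl)-5-vinylcyclohex-2-en-1-one
Product: 14 (4S,5R,6S)-4-{2-[(2S)-3,3-dimethyloxiran-2-yl]ethyl}-6-hydroxy-4,6-dimethyl-5-vinylcyclohex-2-en-1-one
Conditions: L-fructose-derived Shi ketone (30 mol %), KHSO5 (as 2KHSO5·KHSO4·K2SO4), K2CO3, Bu4NHSO4, MeCN/CH2(OMe)2/aq. Na2B4O7 buffer (pH 10.5), 0 °C
Reagents that add atoms: potassium peroxymonosulfate, [K+].[O-]S(=O)(=O)OO
Why: Shi epoxidation: the electrophilic chiral dioxirane should react only with the electron-rich trisubstituted alkene (not the enone or the vinyl group), and the L-series ketone is chosen because the D-fructose-derived ketone gives (R)-configured 2,2-dimethyl-3-alkyloxiranes, whereas the (S)-epoxide is needed for the 3β-oxygen.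

Step 7
Reactants: 14 (4S,5R,6S)-4-{2-[(2S)-3,3-dimethyloxiran-2-yl]ethyl}-6-hydroxy-4,6-dimethyl-5-vinylcyclohex-2-en-1-one
Product: 16 cis-fused 3β,8α-dihydroxy-4,4,8β,10β-tetramethyl-9β-vinyl-5β-decalin-7-one, via titanium alkoxide enolate 15 (not isolated)
Conditions: Cp2TiCl2 (2.5 equiv), Mn dust, THF, 25 °C; the resulting green Cp2TiCl solution added slowly to 14 in THF (0.01 M), 25 °C; then aq. NaH2PO4
Reagents that add atoms: none
Why: Single-electron transfer from trivalent titanium (Cp2TiCl) opens the epoxide at its more substituted C4–O bond to a β-titanoxy tertiary radical, which adds to C5 of the enone; the α-keto radical is reduced by a second Cp2TiCl to a titanium enolate that is protonated on work-up. The closest known reaction type is the titanocene-mediated reductive epoxide opening with intramolecular radical conjugate addition to α,β-unsaturated carbonyl compounds. Ring A closes in a 6-exo-trig mode. The only new stereocentre, C5, is controlled by the tether, which is anchored on the α face of C10 and can reach only the α face of C5, so the junction must be cis (5β-H); C3 is carried over unchanged from the epoxide. The step needs cyclisation to outrun reduction or β-hydride elimination of the tertiary radical and to prefer the enone over the vinyl group; this is secured by the polarity match between the nucleophilic radical and the electron-poor C5, by the quaternary C10 that preorganises the chain, and by the low Cp2TiCl concentration maintained through slow addition.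

Step 8
Reactants: 16 cis-fused 3β,8α-dihydroxy-4,4,8β,10β-tetramethyl-9β-vinyl-5β-decalin-7-one
Product: 17 3β,8α-bis(triethylsilyloxy)-4,4,8β,10β-tetramethyl-9β-vinyl-5β-decalin-7-one
Conditions: Et3SiOTf (3 equiv), 2,6-lutidine, CH2Cl2, −78 → 0 °C
Reagents that add atoms: triethylsilyl trifluoromethanesulfonate, CC[Si](CC)(CC)OS(=O)(=O)C(F)(F)F
Why: Silyl triflate/2,6-lutidine silylation caps both the secondary C3 and the hindered tertiary C8 hydroxyl, removing the vicinal-diol reactivity that would interfere with deoxygenation at C7.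

Step 9
Reactants: 17 3β,8α-bis(triethylsilyloxy)-4,4,8β,10β-tetramethyl-9β-vinyl-5β-decalin-7-one
Product: 18 3β,8α-bis(triethylsilyloxy)-4,4,8β,10β-tetramethyl-9β-vinyl-5β-decalin-7β-ol (7β drawn as the expected epimer; either serves)
Conditions: NaBH4, MeOH/THF, 0 → 25 °C
Reagents that add atoms: none
Why: Borohydride reduction of the ketone, with attack expected from the face away from the axial C9 vinyl group; the C7 configuration is irrelevant because the centre is removed in step 11.

Step 10
Reactants: 18 3β,8α-bis(triethylsilyloxy)-4,4,8β,10β-tetramethyl-9β-vinyl-5β-decalin-7β-ol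
Product: 19 O-[3β,8α-bis(triethylsilyloxy)-4,4,8β,10β-tetramethyl-9β-vinyl-5β-decalin-7β-yl] imidazole-1-carbothioate
Conditions: 1,1'-thiocarbonyldiimidazole, DMAP, toluene, 90 °C
Reagents that add atoms: 1,1'-thiocarbonyldiimidazole, S=C(n1ccnc1)n1ccnc1
Why: Acylation of the only free hydroxyl gives the imidazolyl thionocarbamate required for Barton–McCombie deoxygenation.

Step 11
Reactants: 19 O-[3β,8α-bis(triethylsilyloxy)-4,4,8β,10β-tetramethyl-9β-vinyl-5β-decalin-7β-yl] imidazole-1-carbothioate
Product: 20 3β,8α-bis(triethylsilyloxy)-4,4,8β,10β-tetramethyl-9β-vinyl-5β-decalin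
Conditions: Bu3SnH, AIBN, toluene, 100 °C
Reagents that add atoms: none
Why: Barton–McCombie deoxygenation: the stannyl radical adds to the thiocarbonyl sulfur, the secondary C7 radical is released and reduced by the tin hydride, and the vinyl group could only be attacked in a 4-exo or 5-endo mode, too slow to compete.

Step 12
Reactants: 21 geranyl bromide; 22 1-(trimethylsilyl)propyne
Product: 24 (E)-6,10-dimethylundeca-5,9-dien-1-yne, via silylated enyne 23 (not isolated)
Conditions: 22, n-BuLi, THF, −78 °C; then 21, −78 → 0 °C; then K2CO3, MeOH, 25 °C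
Reagents that add atoms: none
Why: SN2 alkylation of the propargylic lithium reagent (which reacts at its CH2 terminus) by the primary allylic bromide with retention of the E geometry, followed by mild C-desilylation of the alkynylsilane.

Step 13
Reactants: 24 (E)-6,10-dimethylundeca-5,9-dien-1-yne
Product: 26 (1E,5E)-1-iodo-2,6,10-trimethylundeca-1,5,9-triene, via alkenylalane 25 (not isolated)
Conditions: Me3Al, Cp2ZrCl2 (25 mol %), CH2Cl2, 0 → 25 °C; then I2, THF, −30 → 0 °C
Reagents that add atoms: trimethylaluminium, C[Al](C)C; iodine, II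
Why: Negishi zirconium-catalysed carboalumination adds methyl and aluminium syn across the terminal alkyne with aluminium at the terminus, and iodinolysis with retention gives the (E)-trisubstituted alkenyl iodide.

Step 14
Reactants: 20 3β,8α-bis(triethylsilyloxy)-4,4,8β,10β-tetramethyl-9β-vinyl-5β-decalin; 26 (1E,5E)-1-iodo-2,6,10-trimethylundeca-1,5,9-triene
Product: 28 3,8-bis(triethylsilyl) ether of the target, via alkylborane 27 (not isolated)
Conditions: 9-BBN dimer, THF, 25 → 50 °C; then 26, PdCl2(dppf) (5 mol %), AsPh3, Cs2CO3, DMF/H2O, 25 °C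
Reagents that add atoms: none
Why: Anti-Markovnikov hydroboration with 9-BBN occurs at the only unhindered alkene, the vinyl group, and B-alkyl Suzuki–Miyaura coupling with the alkenyl iodide forms C12–C13 with retention of the E geometry.

Step 15
Reactants: 28 3,8-bis(triethylsilyl) ether of the target
Product: 29 IN0670
Conditions: Bu4NF, THF, 25 → 40 °C
Reagents that add atoms: none
Why: Fluoride-mediated cleavage of both triethylsilyl ethers under non-acidic conditions leaves the tertiary alcohol and the acid-sensitive polyene untouched.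

Compound list
1 | melonal, (±)-2,6-dimethylhept-5-enal | CC(C)=CCCC(C)C=O | starting material
2 | methyl vinyl ketone | CC(=O)C=C | starting material
3 | 1-(2,6-dimethylhepta-1,5-dien-1-yl)pyrrolidine (E/Z mixture) | CC(C)=CCCC(C)=CN1CCCC1 | intermediate (not isolated)
4 | (±)-2,6-dimethyl-2-(3-oxobutyl)hept-5-enal | CC(C)=CCCC(C)(C=O)CCC(C)=O | intermediate (not isolated)
5 | (±)-4-methyl-4-(4-methylpent-3-en-1-yl)cyclohex-2-en-1-one | CC(C)=CCCC1(C)CCC(=O)C=C1 | intermediate
6 | (±)-trimethyl{[4-methyl-4-(4-methylpent-3-en-1-yl)cyclohexa-1,5-dien-1-yl]oxy}silane | CC(C)=CCCC1(C)CC=C(O[Si](C)(C)C)C=C1 | intermediate (not isolated)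
7 | 4-methyl-4-(4-methylpent-3-en-1-yl)cyclohexa-2,5-dien-1-one (achiral) | CC(C)=CCCC1(C)C=CC(=O)C=C1 | intermediate
8 | potassium vinyltrifluoroborate | [K+].C=C[B-](F)(F)F | starting material
9 | (4S,5R)-4-methyl-4-(4-methylpent-3-en-1-yl)-5-vinylcyclohex-2-en-1-one (10β-CH3, 9β-vinyl) | C=C[C@@H]1[C@@](C)(CCC=C(C)C)C=CC(=O)C1 | intermediate
10 | lithium dienolate of 9 (C7–OLi, C7=C8) | C=C[C@@H]1[C@@](C)(CCC=C(C)C)C=CC(O[Li])=C1 | intermediate (not isolated)
11 | (4S,5S,6S)-4,6-dimethyl-4-(4-methylpent-3-en-1-yl)-5-vinylcyclohex-2-en-1-one (8α-CH3) | C=C[C@@H]1[C@@](C)(CCC=C(C)C)C=CC(=O)[C@H]1C | intermediate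
12 | potassium dienolate of 11 (C7–OK, C7=C8) | C=C[C@@H]1[C@@](C)(CCC=C(C)C)C=CC(O[K])=C1C | intermediate (not isolated)
13 | (4S,5R,6S)-6-hydroxy-4,6-dimethyl-4-(4-methylpent-3-en-1-yl)-5-vinylcyclohex-2-en-1-one (8α-OH, 8β-CH3) | C=C[C@@H]1[C@@](C)(CCC=C(C)C)C=CC(=O)[C@@]1(C)O | intermediate
14 | (4S,5R,6S)-4-{2-[(2S)-3,3-dimethyloxiran-2-yl]ethyl}-6-hydroxy-4,6-dimethyl-5-vinylcyclohex-2-en-1-one | C=C[C@@H]1[C@@](C)(CC[C@@H]2OC2(C)C)C=CC(=O)[C@@]1(C)O | intermediate (key-step precursor)
15 | bis(chlorotitanocene) 3-alkoxide 6-en-7-olate of 16 | C=C[C@@H]1[C@@]2(C)CC[C@H](O[Ti](Cl)(C3C=CC=C3)C3C=CC=C3)C(C)(C)[C@H]2C=C(O[Ti](Cl)(C3C=CC=C3)C3C=CC=C3)[C@@]1(C)O | intermediate (not isolated)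
16 | cis-fused 3β,8α-dihydroxy-4,4,8β,10β-tetramethyl-9β-vinyl-5β-decalin-7-one | C=C[C@@H]1[C@@]2(C)CC[C@H](O)C(C)(C)[C@H]2CC(=O)[C@@]1(C)O | intermediate (key-step product)
17 | 3β,8α-bis(triethylsilyloxy)-4,4,8β,10β-tetramethyl-9β-vinyl-5β-decalin-7-one | C=C[C@@H]1[C@@]2(C)CC[C@H](O[Si](CC)(CC)CC)C(C)(C)[C@H]2CC(=O)[C@@]1(C)O[Si](CC)(CC)CC | intermediate
18 | 3β,8α-bis(triethylsilyloxy)-4,4,8β,10β-tetramethyl-9β-vinyl-5β-decalin-7β-ol | C=C[C@@H]1[C@@]2(C)CC[C@H](O[Si](CC)(CC)CC)C(C)(C)[C@H]2C[C@H](O)[C@@]1(C)O[Si](CC)(CC)CC | intermediate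
19 | O-(7β-decalinyl) imidazole-1-carbothioate of 18 | C=C[C@@H]1[C@@]2(C)CC[C@H](O[Si](CC)(CC)CC)C(C)(C)[C@H]2C[C@H](OC(=S)n3ccnc3)[C@@]1(C)O[Si](CC)(CC)CC | intermediate
20 | 3β,8α-bis(triethylsilyloxy)-4,4,8β,10β-tetramethyl-9β-vinyl-5β-decalin | C=C[C@@H]1[C@@]2(C)CC[C@H](O[Si](CC)(CC)CC)C(C)(C)[C@H]2CC[C@@]1(C)O[Si](CC)(CC)CC | intermediate
21 | geranyl bromide | CC(C)=CCC/C(C)=C/CBr | starting material
22 | 1-(trimethylsilyl)propyne | CC#C[Si](C)(C)C | starting material
23 | (E)-(6,10-dimethylundeca-5,9-dien-1-yn-1-yl)trimethylsilane | CC(C)=CCC/C(C)=C/CCC#C[Si](C)(C)C | intermediate (not isolated)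
24 | (E)-6,10-dimethylundeca-5,9-dien-1-yne | CC(C)=CCC/C(C)=C/CCC#C | intermediate
25 | dimethyl[(1E,5E)-2,6,10-trimethylundeca-1,5,9-trien-1-yl]alane | CC(C)=CCC/C(C)=C/CC/C(C)=C/[Al](C)C | intermediate (not isolated)
26 | (1E,5E)-1-iodo-2,6,10-trimethylundeca-1,5,9-triene | CC(C)=CCC/C(C)=C/CC/C(C)=C/I | intermediate
27 | B-[2-(decalin-9β-yl)ethyl]-9-borabicyclo[3.3.1]nonane from 20 | B1(CC[C@@H]2[C@@]3(C)CC[C@H](O[Si](CC)(CC)CC)C(C)(C)[C@H]3CC[C@@]2(C)O[Si](CC)(CC)CC)C2CCCC1CCC2 | intermediate (not isolated)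
28 | 3β,8α-bis(triethylsilyloxy)-4,4,8β,10β-tetramethyl-9β-[(3E,7E)-4,8,12-trimethyltrideca-3,7,11-trien-1-yl]-5β-decalin | CC(C)=CCC/C(C)=C/CC/C(C)=C/CC[C@@H]1[C@@]2(C)CC[C@H](O[Si](CC)(CC)CC)C(C)(C)[C@H]2CC[C@@]1(C)O[Si](CC)(CC)CC | intermediate
29 | IN0670, cis-fused 4,4,8β,10β-tetramethyl-9β-[(3E,7E)-4,8,12-trimethyltrideca-3,7,11-trien-1-yl]-5β-decalin-3β,8α-diol | CC(C)=CCC/C(C)=C/CC/C(C)=C/CC[C@@H]1[C@@]2(C)CC[C@H](O)C(C)(C)[C@H]2CC[C@@]1(C)O | target

Total steps: 15. Longest linear sequence: 13 steps (steps 1–11, 14 and 15).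

Steps most likely to fail

1. Step 7. The tertiary radical may be intercepted by a second Cp2TiCl (then β-hydride elimination to an allylic alcohol) before the slow 6-exo closure onto the hindered C5. Fallback (sets out from 14, returns at 16): the radical is generated in a tin hydride chain, where no metal reductant competes. Epoxide 14 is opened at its tertiary carbon with HBr (48% aq., Et2O, −20 °C) to give (4S,5R,6S)-4-[(3S)-4-bromo-3-hydroxy-4-methylpentyl]-6-hydroxy-4,6-dimethyl-5-vinylcyclohex-2-en-1-one F1, with C3 untouched. Slow addition of Bu3SnH/AIBN (benzene, 80 °C) then abstracts bromine and effects the same Giese-type 6-exo cyclisation to give 16.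

2. Step 3. Facial discrimination between the methyl and the homoprenyl substituent at C10 may be poor, so that the C10-epimeric adduct forms alongside 9. Fallback (sets out from 8, returns at 9): the C9–C10 relationship is fixed by the order of two enolate alkylations.
   - Donor 8 is added under the same rhodium catalysis, but with (S)-BINAP, to the known building block (S)-5-(trimethylsilyl)cyclohex-2-en-1-one, anti to silicon, giving trans-3-vinyl-5-(trimethylsilyl)cyclohexan-1-one F2.
   - CuCl2 in DMF removes silicon oxidatively to give 5-vinylcyclohex-2-en-1-one F3.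
   - α′-Deprotonation (LiN(iPr)2) and MeI give trans-6-methyl-5-vinylcyclohex-2-en-1-one F4.
   - A second deprotonation and alkylation with 5-iodo-2-methylpent-2-ene (LiN(iPr)2, DMPU), entering anti to vinyl, give 6-methyl-6-(4-methylpent-3-en-1-yl)-5-vinylcyclohex-2-en-1-one F5 with vinyl cis to methyl.
   - Wharton transposition (H2O2/NaOH to the 2,3-epoxy ketone F6, then N2H4·H2O/AcOH to the transposed allylic alcohol F7) and MnO2 oxidation deliver 9.

3. Step 10. Acylation of the hindered C7 hydroxyl may stall, or the neighbouring silyl group may migrate under forcing conditions. Fallback (sets out from 17, returns at 28): the carbonyl is removed without passing through the C7 carbinol.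
   - Ketone 17 is converted (KN(SiMe3)2, PhNTf2; C6 is the only enolisable carbon) into the 6-en-7-yl triflate F8.
   - Reduction with Pd(OAc)2, PPh3, Bu3N and HCO2H gives the 6-ene F9.
   - 9-BBN hydroborates only the vinyl group to give the borane F10, which is coupled with 26 as in step 14 to give the 6-ene analogue of 28, F11.
   - Diimide (2-nitrobenzenesulfonylhydrazide, Et3N) saturates the cis-disubstituted ring alkene in preference to the trisubstituted chain alkenes, giving 28.

Further compounds
F1 | step 7 | (4S,5R,6S)-4-[(3S)-4-bromo-3-hydroxy-4-methylpentyl]-6-hydroxy-4,6-dimethyl-5-vinylcyclohex-2-en-1-one | C=C[C@@H]1[C@@](C)(CC[C@H](O)C(C)(C)Br)C=CC(=O)[C@@]1(C)O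
F2 | step 3 | trans-3-vinyl-5-(trimethylsilyl)cyclohexan-1-one | C=C[C@@H]1CC(=O)C[C@@H]([Si](C)(C)C)C1
F3 | step 3 | (S)-5-vinylcyclohex-2-en-1-one | C=C[C@@H]1CC(=O)C=CC1
F4 | step 3 | trans-6-methyl-5-vinylcyclohex-2-en-1-one | C=C[C@@H]1[C@@H](C)C(=O)C=CC1
F5 | step 3 | 6-methyl-6-(4-methylpent-3-en-1-yl)-5-vinylcyclohex-2-en-1-one (vinyl cis to methyl) | C=C[C@@H]1[C@@](C)(CCC=C(C)C)C(=O)C=CC1
F6 | step 3 | 2,3-epoxide of F5 (epoxide configuration immaterial) | C=C[C@@H]1[C@@](C)(CCC=C(C)C)C(=O)C2OC2C1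
F7 | step 3 | 4-methyl-4-(4-methylpent-3-en-1-yl)-5-vinylcyclohex-2-en-1-ol (carbinol configuration immaterial) | C=C[C@@H]1[C@@](C)(CCC=C(C)C)C=CC(O)C1
F8 | step 10 | 3β,8α-bis(triethylsilyloxy)-4,4,8β,10β-tetramethyl-9β-vinyl-5β-decal-6-en-7-yl triflate | C=C[C@@H]1[C@@]2(C)CC[C@H](O[Si](CC)(CC)CC)C(C)(C)[C@H]2C=C(OS(=O)(=O)C(F)(F)F)[C@@]1(C)O[Si](CC)(CC)CC
F9 | step 10 | 3β,8α-bis(triethylsilyloxy)-4,4,8β,10β-tetramethyl-9β-vinyl-5β-decal-6-ene | C=C[C@@H]1[C@@]2(C)CC[C@H](O[Si](CC)(CC)CC)C(C)(C)[C@H]2C=C[C@@]1(C)O[Si](CC)(CC)CC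
F10 | step 10 | B-alkyl-9-borabicyclo[3.3.1]nonane from F9 | B1(CC[C@@H]2[C@@]3(C)CC[C@H](O[Si](CC)(CC)CC)C(C)(C)[C@H]3C=C[C@@]2(C)O[Si](CC)(CC)CC)C2CCCC1CCC2
F11 | step 10 | 6-ene analogue of 28 | CC(C)=CCC/C(C)=C/CC/C(C)=C/CC[C@@H]1[C@@]2(C)CC[C@H](O[Si](CC)(CC)CC)C(C)(C)[C@H]2C=C[C@@]1(C)O[Si](CC)(CC)CC
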